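**Plan**

1. Cuts, in retrosynthetic order: the C-4'–O bond of the oxolane (oxygen from C-10'); the two Diels–Alder bonds C-2–C-2' and C-3–C-5', which halve the target into two molecules of one cyclopentadiene guaianolide; in that monomer C-1–C-2 and C-3–C-4 of the five-membered ring; then C-1=C-5 of the cycloheptene and C-5–C-6, C-7–C-11, C-6–C-7 of the lactone part.
2. Enabling feature: the carbocycle C-1'–C-5' (and its twin C-1–C-5) carries at C-4' a methyl group and an oxygen, the trace of a methyl ketone; C-1' is β to it through C-5'; and the C-10' oxygen sits three atoms from C-2' on the same face. C-2'/C-3' can therefore arrive as an ethynylsilane tethered to that oxygen and be annulated onto a 2-acetylcycloheptene.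
3. Forward order: lactone → cycloheptene (metathesis) → cyclopentenol (reductive [3+2]) → cyclopentadiene → norbornene by dimerisation → oxolane by acid.
4. Stereochemistry: C-10 from (S)-linalool; C-7 and C-11 from a diarylprolinol-catalysed Michael addition; C-6 from trans addition to a lactone oxocarbenium ion; C-1 from the silicon tether; C-2, C-3, C-2', C-5' from the endo dimerisation; C-4' from the bridged geometry of the ether closure.

Key step: step 13

Assumption: (S)-(+)-linalool of high enantiomeric purity is taken as commercially available; locants are guaiane locants (C-1 to C-15), primed for the half that reacts as the diene in the dimerisation.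

**Route**

Step 1
Reactants: 1 (S)-(+)-linalool
Product: 2 (3S)-3,7-dimethyl-3-(triethylsilyloxy)octa-1,6-diene
Conditions: Et3SiOTf, 2,6-lutidine, CH2Cl2, −78 → 0 °C
Reagents that add atoms: triethylsilyl trifluoromethanesulfonate, CC[Si](CC)(CC)OS(=O)(=O)C(F)(F)F
Why: Silylation of the hindered tertiary allylic alcohol with a silyl triflate masks the hydroxyl, which would otherwise close onto the aldehyde of step 2 and the nitroalkene of step 3; the C-10 stereocentre is carried over unchanged from linalool.

Step 2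
Reactants: 2 (3S)-3,7-dimethyl-3-(triethylsilyloxy)octa-1,6-diene
Product: 3 (4S)-4-methyl-4-(triethylsilyloxy)hex-5-enal
Conditions: O3 (1 equiv), pyridine, CH2Cl2, −78 °C; then Me2S
Reagents that add atoms: ozone, [O-][O+]=O
Why: Ozonolysis should be selective for the electron-rich trisubstituted alkene over the vinyl group, which is deactivated and shielded by the neighbouring silyloxy-bearing quaternary carbon, when one equivalent of ozone is used at low temperature.

Step 3
Reactants: 3 (4S)-4-methyl-4-(triethylsilyloxy)hex-5-enal; 4 nitromethane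
Product: 6 (1E,5S)-5-methyl-1-nitro-5-(triethylsilyloxy)hepta-1,6-diene, via nitro aldol 5 (not isolated)
Conditions: KOt-Bu (10 mol %), THF/t-BuOH, 0 °C; then MsCl, i-Pr2NEt, CH2Cl2, −20 → 0 °C
Reagents that add atoms: none
Why: Henry addition followed by mesylation and E1cB elimination of the nitro aldol gives the conjugated nitroalkene in its thermodynamically preferred E geometry and forms the C-6–C-7 bond.

Step 4
Reactants: 6 (1E,5S)-5-methyl-1-nitro-5-(triethylsilyloxy)hepta-1,6-diene; 7 propanal
Product: 8 (2S,3S,6S)-2,6-dimethyl-3-(nitromethyl)-6-(triethylsilyloxy)oct-7-enal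
Conditions: (R)-2-[diphenyl(trimethylsilyloxy)methyl]pyrrolidine (10 mol %), hexane, 0 °C → rt
Reagents that add atoms: none
Why: Enamine-catalysed Michael addition of an aldehyde to a nitroalkene: the anti enamine of propanal is shielded on one face by the diphenyl(silyloxy)methyl group and adds through an acyclic synclinal transition state, so the catalyst and not the remote C-10 centre sets C-11 and C-7 as the syn (2S,3S) pair.

Step 5
Reactants: 8 (2S,3S,6S)-2,6-dimethyl-3-(nitromethyl)-6-(triethylsilyloxy)oct-7-enal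
Product: 9 (2S,3S,6S)-2,6-dimethyl-3-(nitromethyl)-6-(triethylsilyloxy)oct-7-enoic acid
Conditions: NaClO2, NaH2PO4, 2-methyl-2-butene, t-BuOH/H2O, 0 °C → rt
Reagents that add atoms: sodium chlorite, [Na+].[O-]Cl=O
Why: Pinnick oxidation converts the aldehyde into the acid under buffered conditions that leave the α-stereocentre, the silyl ether and the alkene (hypochlorite is scavenged) untouched.

Step 6
Reactants: 9 (2S,3S,6S)-2,6-dimethyl-3-(nitromethyl)-6-(triethylsilyloxy)oct-7-enoic acid
Product: 12 (3S,4S)-5-hydroxy-3-methyl-4-[(3S)-3-methyl-3-(triethylsilyloxy)pent-4-en-1-yl]oxolan-2-one, via disodium nitronate 10 (not isolated), via oxo acid 11 (not isolated)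
Conditions: NaOMe (2.2 equiv), MeOH, 0 °C; then aq. TiCl3, NH4OAc (pH 5), 0 °C → rt; citric acid work-up
Reagents that add atoms: water, O
Why: Reductive Nef reaction: trivalent titanium reduces the nitronate to the imine, which hydrolyses to the aldehyde, and the 4-oxo acid closes to the five-membered hydroxy lactone, which shelters the epimerisable C-7 position.

Step 7
Reactants: 12 (3S,4S)-5-hydroxy-3-methyl-4-[(3S)-3-methyl-3-(triethylsilyloxy)pent-4-en-1-yl]oxolan-2-one
Product: 13 (3S,4S)-5-acetoxy-3-methyl-4-[(3S)-3-methyl-3-(triethylsilyloxy)pent-4-en-1-yl]oxolan-2-one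
Conditions: Ac2O, pyridine, DMAP (cat.), CH2Cl2, 0 °C
Reagents that add atoms: acetic anhydride, CC(=O)OC(C)=O
Why: Acetylation of the lactol hydroxyl gives the 5-acetoxy lactone, the standard precursor of a lactone oxocarbenium ion, while the tertiary silyl ether is inert.

Step 8
Reactants: 13 (3S,4S)-5-acetoxy-3-methyl-4-[(3S)-3-methyl-3-(triethylsilyloxy)pent-4-en-1-yl]oxolan-2-one; 14 but-3-en-2-one
Product: 17 (3S,4S,5S)-3-methyl-4-[(3S)-3-methyl-3-(triethylsilyloxy)pent-4-en-1-yl]-5-(3-oxobut-1-en-2-yl)oxolan-2-one, via sulfonium silyl enol ether 15 (not isolated), via sulfonium ketone 16 (not isolated)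
Conditions: 14, Me2S, Me3SiOTf, CH2Cl2, −78 °C; then 13, −78 → −40 °C; then DBU, −40 → 0 °C
Reagents that add atoms: none
Why: Lewis acid- and sulfide-mediated Morita–Baylis–Hillman-type coupling: the enone becomes a β-sulfonio silyl enol ether that adds Mukaiyama-fashion to the acyloxocarbenium ion from the acetate on the face anti to the adjacent C-7 side chain (C-6 set as S, trans lactone), and DBU then expels dimethyl sulfide to restore the α-substituted enone.

Step 9
Reactants: 17 (3S,4S,5S)-3-methyl-4-[(3S)-3-methyl-3-(triethylsilyloxy)pent-4-en-1-yl]-5-(3-oxobut-1-en-2-yl)oxolan-2-one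
Product: 18 (3S,3aS,6S,8aS)-8-acetyl-3,6-dimethyl-6-(triethylsilyloxy)-3,3a,4,5,6,8a-hexahydro-2H-cyclohepta[b]furan-2-one
Conditions: second-generation Hoveyda–Grubbs catalyst (10 mol %), toluene (2 mM), 80 °C
Reagents that add atoms: none
Why: Ring-closing metathesis between the vinyl group and the 1,1-disubstituted enone alkene closes the seven-membered ring as the trisubstituted 2-acetylcycloheptene with loss of ethene, without touching a stereocentre.

Step 10
Reactants: 18 (3S,3aS,6S,8aS)-8-acetyl-3,6-dimethyl-6-(triethylsilyloxy)-3,3a,4,5,6,8a-hexahydro-2H-cyclohepta[b]furan-2-one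
Product: 19 (3S,3aS,6S,8aS)-8-acetyl-6-hydroxy-3,6-dimethyl-3,3a,4,5,6,8a-hexahydro-2H-cyclohepta[b]furan-2-one
Conditions: HF·pyridine, pyridine, THF, 0 °C → rt
Reagents that add atoms: none
Why: Buffered fluoride cleaves the tertiary triethylsilyl ether under conditions that spare the lactone, the enone and the tertiary allylic alcohol that is set free.

Step 11
Reactants: 20 dichlorodimethylsilane; 21 ethynylmagnesium bromide
Product: 22 chloro(ethynyl)dimethylsilane
Conditions: 20 (5 equiv), THF, −78 → 0 °C; fractional distillation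
Reagents that add atoms: none
Why: Mono-substitution of the dichlorosilane, used in excess, by the alkynyl Grignard reagent is a standard route to alkynylchlorosilanes, and the product is separated by distillation.

Step 12
Reactants: 19 (3S,3aS,6S,8aS)-8-acetyl-6-hydroxy-3,6-dimethyl-3,3a,4,5,6,8a-hexahydro-2H-cyclohepta[b]furan-2-one; 22 chloro(ethynyl)dimethylsilane
Product: 23 (3S,3aS,6S,8aS)-8-acetyl-6-{[ethynyl(dimethyl)silyl]oxy}-3,6-dimethyl-3,3a,4,5,6,8a-hexahydro-2H-cyclohepta[b]furan-2-one
Conditions: imidazole, DMAP (cat.), CH2Cl2, 0 °C → rt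
Reagents that add atoms: none
Why: Imidazole-promoted silylation with the small dimethylsilyl chloride should reach the tertiary hydroxyl and installs the two-carbon unit C-2/C-3 as a temporary silicon tether on the C-10 oxygen.

Step 13
Reactants: 23 (3S,3aS,6S,8aS)-8-acetyl-6-{[ethynyl(dimethyl)silyl]oxy}-3,6-dimethyl-3,3a,4,5,6,8a-hexahydro-2H-cyclohepta[b]furan-2-one
Product: 24 (1R,4S,5S,6S,7S,10S,11S)-4-hydroxy-2,O-10-(dimethylsilanediyl)guai-2-en-12,6-olide (cis-fused cyclopentenol; C-2 joined through SiMe2 to the C-10 oxygen; hydroxyl cis to H-5)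
Conditions: Ni(cod)2 (15 mol %), PBu3 (30 mol %), Et3B (3 equiv), i-PrOH/THF 1:8, 50 °C
Reagents that add atoms: none
Why: Proposed new method: zerovalent nickel should couple the enone and the tethered ethynylsilane by oxidative cyclisation (C-1–C-2 bond, nickel enolate), the alcohol protonates the enolate at C-5, and the alkenylnickel then adds to the unveiled methyl ketone (C-3–C-4 bond) before triethylborane returns the metal to its zerovalent state; the closest known reaction type is the nickel-catalysed reductive [3+2] cycloaddition of enals or enones with alkynes, including carbon-tethered alkynyl enals, whereas a silyl ether tether on an ethynylsilane and a hindered 2-acylcycloalkene have not been shown. The oxasilolane ring closes 5-exo-dig (the silicon-bearing alkyne carbon attacks C-1) and the cyclopentenol ring closes 5-exo-trig onto the ketone. C-1 is set by the three-atom O–Si tether from the C-10 oxygen, which can deliver C-2 only to the face of the cycloheptene syn to that oxygen (cis-fused five-membered ring), which is the natural 1R configuration; C-5 (protonation) and C-4 (carbonyl face) are expected as drawn but are erased in step 14, so either epimer serves. The step needs regioselectivity (which alkyne carbon meets C-1) and chemoselectivity (enone–alkyne coupling over alkyne oligomerisation, no loss of the β-acyloxy group at C-6 from the nickel enolate); these are secured by the tether, by the intramolecularity and by the protic medium that quenches the enolate at once.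

Step 14
Reactants: 24 (1R,4S,5S,6S,7S,10S,11S)-4-hydroxy-2,O-10-(dimethylsilanediyl)guai-2-en-12,6-olide
Product: 25 (1R,6S,7S,10S,11S)-2,O-10-(dimethylsilanediyl)guaia-2,4-dien-12,6-olide
Conditions: methyl N-(triethylammoniosulfonyl)carbamate (Burgess reagent), PhH/THF, rt
Reagents that add atoms: none
Why: Burgess dehydration of the only free hydroxyl, the tertiary allylic C-4 carbinol (the C-10 oxygen is held in the siloxane), should remove H-5 to give the endocyclic conjugated cyclopentadiene, which is too hindered to dimerise because both diene termini are fully substituted.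

Step 15
Reactants: 25 (1R,6S,7S,10S,11S)-2,O-10-(dimethylsilanediyl)guaia-2,4-dien-12,6-olide (two molecules)
Product: 27 absinthin, via monomer diene 26 (not isolated)
Conditions: Bu4NF/AcOH 1:1 (3 equiv), THF, 0 °C → rt; pH 7 work-up; then neat, rt, dark, several days
Reagents that add atoms: none
Why: Buffered fluoride should open the strained oxasilole and protodesilylate the dienylsilane without deprotonating the cyclopentadiene, and the freed monomer then undergoes the head-to-head endo Diels–Alder dimerisation that guaianolide cyclopentadienes of this type show and that is the presumed biosynthesis (C-2=C-3 of one molecule adds to C-2'/C-5' of the other on the less hindered faces, C-3 bonding to C-5'), which sets C-2, C-3, C-2' and C-5'.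

Step 16
Reactants: 27 absinthin
Product: 28 anabsinthin
Conditions: TsOH·H2O (cat.), CHCl3, rt
Reagents that add atoms: none
Why: Acid-catalysed intramolecular hydroalkoxylation (the known acid isomerisation of absinthin): Markovnikov protonation of the strained norbornene alkene at C-3' gives the tertiary C-4' cation, which the C-10' hydroxyl held above it captures to close the oxolane, the bridged framework dictating the C-4' configuration while the tetrasubstituted C-4=C-5 alkene of the other half stays.

**Compound list**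

1 | (S)-(+)-linalool | C=C[C@@](C)(O)CCC=C(C)C | starting material
2 | (3S)-3,7-dimethyl-3-(triethylsilyloxy)octa-1,6-diene | C=C[C@@](C)(O[Si](CC)(CC)CC)CCC=C(C)C | intermediate
3 | (4S)-4-methyl-4-(triethylsilyloxy)hex-5-enal | C=C[C@@](C)(O[Si](CC)(CC)CC)CCC=O | intermediate
4 | nitromethane | C[N+](=O)[O-] | starting material
5 | (5S)-5-methyl-1-nitro-5-(triethylsilyloxy)hept-6-en-2-ol (nitro aldol, both C-2 epimers) | C=C[C@@](C)(O[Si](CC)(CC)CC)CCC(O)C[N+](=O)[O-] | intermediate
6 | (1E,5S)-5-methyl-1-nitro-5-(triethylsilyloxy)hepta-1,6-diene | C=C[C@@](C)(O[Si](CC)(CC)CC)CC/C=C/[N+](=O)[O-] | intermediate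
7 | propanal | CCC=O | starting material
8 | (2S,3S,6S)-2,6-dimethyl-3-(nitromethyl)-6-(triethylsilyloxy)oct-7-enal | O=C[C@@H](C)[C@@H](C[N+](=O)[O-])CC[C@](C)(O[Si](CC)(CC)CC)C=C | intermediate
9 | (2S,3S,6S)-2,6-dimethyl-3-(nitromethyl)-6-(triethylsilyloxy)oct-7-enoic acid | OC(=O)[C@@H](C)[C@@H](C[N+](=O)[O-])CC[C@](C)(O[Si](CC)(CC)CC)C=C | intermediate
10 | disodium nitronate carboxylate of 9 | [Na+].[Na+].[O-]C(=O)[C@@H](C)[C@@H](C=[N+]([O-])[O-])CC[C@](C)(O[Si](CC)(CC)CC)C=C | intermediate
11 | (2S,3S,6S)-3-formyl-2,6-dimethyl-6-(triethylsilyloxy)oct-7-enoic acid | OC(=O)[C@@H](C)[C@@H](C=O)CC[C@](C)(O[Si](CC)(CC)CC)C=C | intermediate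
12 | (3S,4S)-5-hydroxy-3-methyl-4-[(3S)-3-methyl-3-(triethylsilyloxy)pent-4-en-1-yl]oxolan-2-one (both C-5 epimers) | O=C1OC(O)[C@@H](CC[C@](C)(O[Si](CC)(CC)CC)C=C)[C@@H]1C | intermediate
13 | (3S,4S)-5-acetoxy-3-methyl-4-[(3S)-3-methyl-3-(triethylsilyloxy)pent-4-en-1-yl]oxolan-2-one (both C-5 epimers) | O=C1OC(OC(C)=O)[C@@H](CC[C@](C)(O[Si](CC)(CC)CC)C=C)[C@@H]1C | intermediate
14 | but-3-en-2-one (methyl vinyl ketone) | CC(=O)C=C | starting material
15 | dimethyl[3-(trimethylsilyloxy)but-2-en-1-yl]sulfonium trifluoromethanesulfonate | C[S+](C)CC=C(C)O[Si](C)(C)C.[O-]S(=O)(=O)C(F)(F)F | intermediate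
16 | dimethyl{2-[(2S,3S,4S)-4-methyl-3-[(3S)-3-methyl-3-(triethylsilyloxy)pent-4-en-1-yl]-5-oxooxolan-2-yl]-3-oxobutyl}sulfonium trifluoromethanesulfonate | CC(=O)C(C[S+](C)C)[C@H]1OC(=O)[C@@H](C)[C@@H]1CC[C@](C)(O[Si](CC)(CC)CC)C=C.[O-]S(=O)(=O)C(F)(F)F | intermediate
17 | (3S,4S,5S)-3-methyl-4-[(3S)-3-methyl-3-(triethylsilyloxy)pent-4-en-1-yl]-5-(3-oxobut-1-en-2-yl)oxolan-2-one | CC(=O)C(=C)[C@H]1OC(=O)[C@@H](C)[C@@H]1CC[C@](C)(O[Si](CC)(CC)CC)C=C | intermediate
18 | (3S,3aS,6S,8aS)-8-acetyl-3,6-dimethyl-6-(triethylsilyloxy)-3,3a,4,5,6,8a-hexahydro-2H-cyclohepta[b]furan-2-one | CC(=O)C1=C[C@@](C)(O[Si](CC)(CC)CC)CC[C@H]2[C@H](C)C(=O)O[C@H]12 | intermediate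
19 | (3S,3aS,6S,8aS)-8-acetyl-6-hydroxy-3,6-dimethyl-3,3a,4,5,6,8a-hexahydro-2H-cyclohepta[b]furan-2-one | CC(=O)C1=C[C@@](C)(O)CC[C@H]2[C@H](C)C(=O)O[C@H]12 | intermediate
20 | dichlorodimethylsilane | C[Si](C)(Cl)Cl | starting material
21 | ethynylmagnesium bromide | C#C[Mg]Br | starting material
22 | chloro(ethynyl)dimethylsilane | C#C[Si](C)(C)Cl | intermediate
23 | (3S,3aS,6S,8aS)-8-acetyl-6-{[ethynyl(dimethyl)silyl]oxy}-3,6-dimethyl-3,3a,4,5,6,8a-hexahydro-2H-cyclohepta[b]furan-2-one | CC(=O)C1=C[C@@](C)(O[Si](C)(C)C#C)CC[C@H]2[C@H](C)C(=O)O[C@H]12 | intermediate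
24 | (1R,4S,5S,6S,7S,10S,11S)-4-hydroxy-2,O-10-(dimethylsilanediyl)guai-2-en-12,6-olide | C[C@@]1(O)C=C2[C@@H]3[C@H]1[C@H]1OC(=O)[C@@H](C)[C@@H]1CC[C@]3(C)O[Si]2(C)C | intermediate
25 | (1R,6S,7S,10S,11S)-2,O-10-(dimethylsilanediyl)guaia-2,4-dien-12,6-olide | CC1=C2[C@H]3OC(=O)[C@@H](C)[C@@H]3CC[C@]4(C)O[Si](C)(C)C(=C1)[C@H]24 | intermediate
26 | (1R,6S,7S,10S,11S)-10-hydroxyguaia-2,4-dien-12,6-olide (monomer diene) | CC1=C2[C@H]3OC(=O)[C@@H](C)[C@@H]3CC[C@](C)(O)[C@@H]2C=C1 | intermediate
27 | absinthin | CC1=C2[C@H]3OC(=O)[C@@H](C)[C@@H]3CC[C@](C)(O)[C@@H]2[C@H]2[C@H]3C=C(C)[C@@]4([C@H]5OC(=O)[C@@H](C)[C@@H]5CC[C@](C)(O)[C@H]34)[C@@H]12 | intermediate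
28 | anabsinthin | CC1=C2[C@H]3OC(=O)[C@@H](C)[C@@H]3CC[C@](C)(O)[C@@H]2[C@H]2[C@H]3C[C@]4(C)O[C@@]5(C)CC[C@H]6[C@H](C)C(=O)O[C@@H]6[C@@]4([C@@H]35)[C@@H]12 | target

**Step count**

Total: 16 steps. Longest linear sequence: 15 steps (steps 1–10 and 12–16; step 11 prepares the silyl chloride).

**Steps most likely to fail**

Step 13 (proposed new method). The nickel may oligomerise the terminal alkyne or insert into the allylic lactone C–O bond, the alcohol may solvolyse the alkynyl–silicon bond, or the alkenylnickel may fail to add to the hindered ketone. Fallback without tether, by known chemistry: setting out from 18, the known intermolecular nickel-catalysed reductive [3+2] cycloaddition with ethynyltrimethylsilane (Ni(cod)2, PBu3, Et3B, MeOH/THF, 50 °C) should give the 3-trimethylsilyl cyclopentenol F1, with silicon next to the carbinol as is usual for silylalkynes. Hydroxyl-assisted protodesilylation (Bu4NF, THF, 0 °C) should then give the cyclopentenol silyl ether F2. Burgess dehydration gives the silyl-protected monomer F3, which should dimerise on standing neat to bis(triethylsilyl)absinthin F4, and HF·pyridine returns to the route at 27. In this variant C-1 rests on substrate control only; the 1,5-hydrogen shift of 5-alkylcyclopentadienes should let C-1 epimers equilibrate before the cycloaddition.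

Step 15. Cleavage of the dienyl carbon–silicon bond may be sluggish, or the cyclopentadiene may scramble (1,5-hydrogen shift or fluoride-induced deprotonation) before it dimerises. Fallback: setting out from 24, acetylation of the tertiary allylic carbinol (Ac2O, DMAP, Et3N, 40 °C; the C-10 oxygen is still in the siloxane) gives the acetate F5. Bu4NF (THF, 50 °C) then removes silicon while the ring is still a non-acidic cyclopentene and gives the hydroxy acetate F6. Pd(PPh3)4 (zerovalent palladium) with Et3N in THF then forms the diene by the known palladium-catalysed 1,4-elimination of allylic acetates under neutral conditions; this gives 26, which returns to the route at 27 on concentration.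

Step 8. The silyl triflate may ionise the tertiary allylic silyl ether, the enone may polymerise, or the addition may lack trans selectivity at C-6. Fallback: setting out from 13, Lewis acid-mediated alkynylation of the same oxocarbenium ion with trimethyl(prop-1-yn-1-yl)silane (SnCl4, CH2Cl2, −78 °C) gives the trans propynyl lactone F7. Ring-closing enyne metathesis (second-generation Grubbs catalyst, ethene atmosphere, CH2Cl2, 40 °C) gives the 8-isopropenyl cycloheptene F8. Cleavage of its exposed 1,1-disubstituted alkene (OsO4 cat., NaIO4, 2,6-lutidine, dioxane/H2O) returns to the route at 18.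

**Further compounds**

F1 | step 13 | (1S,4S,5S,6S,7S,10S,11S)-4-hydroxy-10-(triethylsilyloxy)-3-(trimethylsilyl)guai-2-en-12,6-olide | C[C@@]1(O)C([Si](C)(C)C)=C[C@@H]2[C@H]1[C@H]1OC(=O)[C@@H](C)[C@@H]1CC[C@]2(C)O[Si](CC)(CC)CC
F2 | step 13 | (1R,4R,5S,6S,7S,10S,11S)-4-hydroxy-10-(triethylsilyloxy)guai-2-en-12,6-olide | C[C@@]1(O)C=C[C@@H]2[C@H]1[C@H]1OC(=O)[C@@H](C)[C@@H]1CC[C@]2(C)O[Si](CC)(CC)CC
F3 | step 13 | (1R,6S,7S,10S,11S)-10-(triethylsilyloxy)guaia-2,4-dien-12,6-olide | CC1=C2[C@H]3OC(=O)[C@@H](C)[C@@H]3CC[C@](C)(O[Si](CC)(CC)CC)[C@@H]2C=C1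
F4 | step 13 | 10,10'-bis-O-(triethylsilyl)absinthin | CC1=C2[C@H]3OC(=O)[C@@H](C)[C@@H]3CC[C@](C)(O[Si](CC)(CC)CC)[C@@H]2[C@H]2[C@H]3C=C(C)[C@@]4([C@H]5OC(=O)[C@@H](C)[C@@H]5CC[C@](C)(O[Si](CC)(CC)CC)[C@H]34)[C@@H]12
F5 | step 15 | 4-O-acetate of 24 | CC(=O)O[C@]1(C)C=C2[C@@H]3[C@H]1[C@H]1OC(=O)[C@@H](C)[C@@H]1CC[C@]3(C)O[Si]2(C)C
F6 | step 15 | (1R,4R,5S,6S,7S,10S,11S)-4-acetoxy-10-hydroxyguai-2-en-12,6-olide | CC(=O)O[C@]1(C)C=C[C@@H]2[C@H]1[C@H]1OC(=O)[C@@H](C)[C@@H]1CC[C@]2(C)O
F7 | step 8 | (3S,4S,5S)-3-methyl-4-[(3S)-3-methyl-3-(triethylsilyloxy)pent-4-en-1-yl]-5-(prop-1-yn-1-yl)oxolan-2-one | CC#C[C@H]1OC(=O)[C@@H](C)[C@@H]1CC[C@](C)(O[Si](CC)(CC)CC)C=C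
F8 | step 8 | (3S,3aS,6S,8aS)-3,6-dimethyl-8-(prop-1-en-2-yl)-6-(triethylsilyloxy)-3,3a,4,5,6,8a-hexahydro-2H-cyclohepta[b]furan-2-one | CC(=C)C1=C[C@@](C)(O[Si](CC)(CC)CC)CC[C@H]2[C@H](C)C(=O)O[C@H]12
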